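A ratio was what I set out to watch: the time a slowly added charge has spent in the flask on average, against the time of reading. With an addition spread evenly over 4.0 h and a reading at 6.0 h, this mean age is 4.00 h, a ratio of 0.667. A flask charged together at the start has the full reading time as its mean age, so it stands at the top of this scale, and the slow flasks stand below it.

| flask | starting complex | incoming ligand | leaving ligand | remark | time |
|---|---|---|---|---|---|
| green | 0.10 M | 1.8 equiv | 5 equiv | run made earlier |  |
| blue | 0.10 M | 0.90 equiv | 5 equiv | run made earlier |  |
| red | 0.10 M | 1.4 equiv | 5 equiv | run made earlier |  |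
| Tuesday's | 0.10 M | 1.80 equiv (in portions, 4, over 4.0 h) | 5.00 equiv | first portion at the start, last at 4.0 h | 6.0 h |
| Wednesday's | 0.10 M | 1.80 equiv (fed, over 4.0 h) | 5.00 equiv | all else is in the flask from the start; the feed brings no volume worth counting | 6.0 h |
| Saturday's | 0.10 M | 1.80 equiv | 5.00 equiv | everything together at the start | 6.0 h |
| Thursday's | 0.10 M (fed, over 4.0 h) | 1.80 equiv | 5.00 equiv | all else is in the flask from the start; the feed brings no volume worth counting | 6.0 h |

| green: time / h | green: complex with three exchanged / % | blue: time / h | blue: complex with three exchanged / % | red: time / h | red: complex with three exchanged / % |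
|---|---|---|---|---|---|
| 0.250 | 2 | 0.417 | 1 | 0.417 | 4 |
| 0.417 | 6 | 1.00 | 6 | 1.00 | 17 |
| 0.667 | 14 | 2.00 | 13 | 2.00 | 27 |
| 1.00 | 19 | 3.00 | 16 | 3.00 | 32 |
| 1.50 | 28 | 4.00 | 19 | 4.00 | 35 |
| 2.50 | 40 | 6.00 | 19 | 6.00 | 38 |
| 4.00 | 46 | 8.00 | 18 | 8.00 | 37 |

(readings scatter by 1.5 percentage points)

1. the flask with the highest amount of complex with three exchanged, in percent of the starting complex charged ("all alike" if they lie within 1.5 percentage points) (Tuesday's / Wednesday's / Saturday's / Thursday's / all alike)
2. final complex with three exchanged, as a percentage of the starting complex charged, in Tuesday's
3. final complex with three exchanged, as a percentage of the starting complex charged, in Wednesday's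
4. final complex with three exchanged, as a percentage of the starting complex charged, in Saturday's
5. final complex with three exchanged, as a percentage of the starting complex charged, in Thursday's

- a reading or a percentage of leaving ligand counts all its forms, free or not

The runs gave me a ladder of times. First came the lag, or induction period: green read 2 % at 0.250 h. Then came the climb, which took hours: green read 40 % at 2.50 h and 46 % at 4.00 h. Then came the tail: red moved from 35 % at 4.00 h to 38 % at 6.00 h, and blue read 19 % at 4.00 h and 19 % at 6.00 h. The addition therefore lasted as long as the climb, so I expected the slow flasks to be read while still on it.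

My rule was that a slow flask reads what green, with the same totals, read at the mean age. That gave about 46 % for Tuesday's, Wednesday's and Thursday's alike, whichever reagent was added slowly. For Saturday's I scaled green by red's last rise and got 49.9 %. I therefore put Saturday's on top, since its mean age is longer.

The forecast differed on Thursday's. It gave Tuesday's 46 %, Wednesday's 43 %, Saturday's 49 % and Thursday's 51 %, and named Thursday's as highest, reasoning that “Feeding complex into excess ligand drives each portion quickly through to product”.

The flasks gave 44.4 % for Tuesday's, 45.5 % for Wednesday's, 51.0 % for Saturday's and 45.9 % for Thursday's, so Saturday's stood highest.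

    starting complex + incoming ligand → leaving ligand + complex with one exchanged (k = 0.108 M⁻¹ min⁻¹)
    complex with one exchanged + incoming ligand → leaving ligand + complex with two exchanged (k = 0.982 M⁻¹ min⁻¹)
    complex with two exchanged + incoming ligand → leaving ligand + complex with three exchanged (k = 0.735 M⁻¹ min⁻¹)
    leaving ligand + incoming ligand ⇌ idle adduct, settled at all times (K = 1.58 M⁻¹)

The slow flasks, at a mean age of 4.00 h, lay within 1.5 percentage points of each other, and Saturday's led them. Without the joining of leaving ligand and incoming ligand to idle adduct, Saturday's lead over Tuesday's shrinks from 6.6 points to 3 points. At 6.00 h, c(idle adduct) was 0.0128 M in Tuesday's against 0.00413 M in Saturday's. Read at 25 h, Tuesday's had a mean age of 23.0 h and stood at 54.1 %, the value Saturday's reaches at 60.0 h, 54.1 %.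

The numbers in the tables stem from a simulated flask with made-up constants, and the scatter is random.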